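Between the first and last readings of Tuesday's flask, left-handed substrate gains 7.5 percentage points and left-handed product 3.4 points, so the late movement to watch is in the substrate.

the same everywhere: catalyst 25 mM
- Tuesday's: left-handed substrate 1 M; right-handed substrate 1 M; reagent 0.60 M; the very flask that is asked about, followed so far
- Thursday's: left-handed substrate 0.67 M; right-handed substrate 0.67 M; reagent 0.60 M; run made earlier
- flask: left-handed substrate 1.0 M; right-handed substrate 1.0 M; reagent 0.600 M; time 50 min

Tuesday's run (percent of the left-handed substrate and right-handed substrate together charged)

| time / min | left-handed product / % | left-handed substrate / % |
|---|---|---|
| 4.00 | 27.8 | 28.1 |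
| 12.0 | 28.2 | 32.5 |
| 25.0 | 30.1 | 33.3 |
| 40.0 | 29.8 | 35.4 |
| 50.0 | 31.2 | 35.6 |

Thursday's run (percent of the left-handed substrate and right-handed substrate together charged)

| time / s | left-handed product / % | left-handed substrate / % |
|---|---|---|
| 25.0 | 14.7 | 36.5 |
| 50.0 | 19.8 | 28.5 |
| 80.0 | 26.9 | 24.0 |
| 90.0 | 27.6 | 24.7 |
| 120 | 31.0 | 23.1 |

(scatter of a reading: 1 percentage point)

- epsilon: at 50 min add catalyst, 100% of the amount charged, then wait 25 min
- alpha: at 50 min take out 90% of the left-handed product then present, then wait 25 min
- eta: at 50 min add reagent, 100% of the amount charged, then wait 25 min
- delta: change nothing and wait 25 min more

- catalyst is single-handed; left-handed substrate and right-handed substrate are mirror images of each other, charged as a racemate, each of them at the stated concentration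
- what is taken out of left-handed product is counted as made
- additions bring no volume worth counting

1. left-handed product, in percent of the left-handed substrate and right-handed substrate together first charged, at 50 min
2. what to do for the largest gain in left-handed product; "none" if nothing gains more than 2 percentage points (epsilon / alpha / eta / delta / none)
3. left-handed product present, with what was taken out counted in, in percent of the left-handed substrate and right-handed substrate together first charged, after epsilon
4. left-handed product present, with what was taken out counted in, in percent of the left-handed substrate and right-handed substrate together first charged, after alpha

We measure the flask against the reagent ceiling, the limiting reagent's limit: the share of both substrates together that the charged reagent can turn into product at one reagent each, here 30.0%.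

The fastest rung is the reagent. At Thursday's first reading, 67.2% of its reagent remains. Counting one left-handed substrate lost per reagent, 70.6% of its left-handed substrate remains at that reading, so the two fall together and we take the rate as proportional to reagent times left-handed substrate, a second-order law. Integrated in closed form, the logarithm of the ratio of those two remaining fractions grows in proportion to time and to the difference of the charges, which gives a rough 0.0285 M⁻¹ s⁻¹ from this one reading. With Tuesday's charges, the same law puts the reagent's half-life at about 29.6 s. Tuesday's first reading already stands at 92.7% of the ceiling.

The next rung is the substrates. Reckoning right-handed substrate by difference, its excess over left-handed substrate falls from 16.0% to 6.80% between the first two readings. That is a rough half-life of 6.48 min, much longer than the reagent's. Once level, each substrate should hold 35.0%.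

So we commit to 30.0% now, and to 30.0% after epsilon or alpha, since neither moves the ceiling. Eta lifts it to 60.0%, so eta is our choice.

The forecast gives 30.2% now, 30.5% after epsilon, 30.5% after alpha and eta as best, holding that “The flask is therefore out of reagent”.

The simulated flask gives 29.5% now, with 0% of its reagent left, then 29.5% after epsilon and 29.5% after alpha. Its best move is eta, gaining 29 points.

    reagent + catalyst + left-handed substrate → catalyst + left-handed product (k = 0.935 M⁻² s⁻¹)
    reagent + catalyst + right-handed substrate → catalyst + right-handed product (k = 0.0120 M⁻² s⁻¹)
    left-handed substrate ⇌ right-handed substrate (k = 0.00106 s⁻¹)

The falling level of reagent is the reason this flask stops: the same run with that fall taken away reaches 90.2% of left-handed product against 29.5%. The ceiling of 30.0% is shared, with 0.531% going to right-handed product. In the neighbour charged with 1.5 M of reagent, the ceiling is 75.0%, and that flask holds 3.36% of right-handed product and 71.6% of left-handed product.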